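Numbering the decalin C1 (quaternary), C2 (sec-butyl), C3=C4, C4a, C5 (ester O), C6 (OH), C7, C8 (methyl), C8a, with ring A the cyclohexene and ring B the cyclohexane, the plan cuts C6–C7 and C4a–C8a, which unzips both rings into one chain: a (Z)-alkenyl epoxy aldehyde whose quaternary carbon carries a trisubstituted allylsilane. One Lewis acid operation closes ring A by a silyl-terminated, limonene-type cation–olefin cyclisation at the allylic epoxide carbon and ring B by a type 2 carbonyl-ene reaction of the isopropenyl group just released. It exploits the allylic position of C4a beside the ring A double bond and the 1,3-relation of the C6 carbinol and the methyl-bearing C8 in ring B.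

Key step: step 13

Remark: (R)-2-methylbutan-1-ol and (E)-3-iodoprop-2-en-1-ol are taken as catalogue compounds, and in step 5 the antipode of the chiral ligand is the one that a model ketoester shows to deliver the (2R,3S) product.

Step 1
Reactants: 1 3-((tert-butyldimethylsilyl)oxy)propanal; 2 methyl propanoate
Product: 3 methyl 5-((tert-butyldimethylsilyl)oxy)-3-hydroxy-2-methylpentanoate (mixture of diastereomers)
Conditions: LDA, THF, −78 °C, 2 then 1; aq. NH4Cl
Reagents that add atoms: none
Why: Aldol addition of the lithium enolate of 2 to aldehyde 1; neither new stereocentre needs control, since one is oxidised in step 2 and the other becomes the enolisable carbon of 4.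

Step 2
Reactants: 3 methyl 5-((tert-butyldimethylsilyl)oxy)-3-hydroxy-2-methylpentanoate
Product: 4 methyl 5-((tert-butyldimethylsilyl)oxy)-2-methyl-3-oxopentanoate (racemic)
Conditions: Dess–Martin periodinane, CH2Cl2, rt
Reagents that add atoms: none
Why: Dess–Martin oxidation of the secondary alcohol to the β-keto ester under neutral conditions that keep the silyl ether.

Step 3
Reactants: 5 (R)-2-methylbutan-1-ol
Product: 7 (4R)-4-methylhex-1-yn-3-ol (both C3 epimers), via (R)-2-methylbutanal 6 (not isolated)
Conditions: (COCl)2, DMSO, CH2Cl2, −78 °C; i-Pr2NEt; then HC≡CMgBr (excess), THF, −78 → 0 °C; aq. NH4Cl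
Reagents that add atoms: ethynylmagnesium bromide, C#C[Mg]Br
Why: Swern oxidation followed in the same pot by Grignard addition avoids isolating the volatile, easily racemised α-branched aldehyde 6; the sec-butyl centre comes unchanged from 5 and the carbinol centre is not controlled because step 5 ionises it.

Step 4
Reactants: 7 (4R)-4-methylhex-1-yn-3-ol
Product: 8 (4R)-4-methylhex-1-yn-3-yl 2,3,4,5,6-pentafluorobenzoate (both C3 epimers)
Conditions: C6F5COCl, Et3N, DMAP (cat.), CH2Cl2, 0 °C
Reagents that add atoms: pentafluorobenzoyl chloride, O=C(Cl)c1c(F)c(F)c(F)c(F)c1F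
Why: Acylation (DMAP-catalysed esterification) installs the pentafluorobenzoate, the leaving group that lets aliphatic propargylic esters ionise under copper catalysis.

Step 5
Reactants: 4 methyl 5-((tert-butyldimethylsilyl)oxy)-2-methyl-3-oxopentanoate; 8 (4R)-4-methylhex-1-yn-3-yl pentafluorobenzoate
Product: 9 methyl (2R,3S,4R)-2-[3-((tert-butyldimethylsilyl)oxy)propanoyl]-3-ethynyl-2,4-dimethylhexanoate
Conditions: Cu(MeCN)4BF4 (5 mol %), chiral tridentate P,N,N ketimine ligand (6 mol %), i-Pr2NEt, MeOH, −20 °C
Reagents that add atoms: none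
Why: Copper-catalysed asymmetric propargylic substitution: the terminal alkyne forms a copper acetylide that ionises the pentafluorobenzoate to a copper allenylidene (erasing the carbinol centre), and the enol of 4 adds to the γ-carbon, the ligand pocket fixing the face of the allenylidene (C3, S) and the approach of the tetrasubstituted enol (quaternary C2, R), while the sec-butyl centre is not touched.

Step 6
Reactants: 9 methyl (2R,3S,4R)-2-[3-((tert-butyldimethylsilyl)oxy)propanoyl]-3-ethynyl-2,4-dimethylhexanoate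
Product: 10 (2S,3S,4R)-2-[3-((tert-butyldimethylsilyl)oxy)-1-hydroxypropyl]-3-ethynyl-2,4-dimethylhexan-1-ol (both carbinol epimers)
Conditions: LiAlH4, THF, −20 → 0 °C; H2O/NaOH work-up
Reagents that add atoms: none
Why: Hydride reduction (LiAlH4) of ketone and ester to the diol prepares the ester carbon for adjustment to the aldehyde level; the new carbinol centre is lost again in step 7 and the silyl ether and alkyne are inert.

Step 7
Reactants: 10 (2S,3S,4R)-2-[3-((tert-butyldimethylsilyl)oxy)-1-hydroxypropyl]-3-ethynyl-2,4-dimethylhexan-1-ol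
Product: 11 (2S,3S,4R)-2-[3-((tert-butyldimethylsilyl)oxy)propanoyl]-3-ethynyl-2,4-dimethylhexanal
Conditions: Dess–Martin periodinane (3 equiv), pyridine, CH2Cl2, 0 °C → rt
Reagents that add atoms: none
Why: Dess–Martin oxidation of both hydroxyls gives the keto aldehyde, which cannot enolise toward its quaternary carbon and therefore keeps that centre.

Step 8
Reactants: 11 (2S,3S,4R)-2-[3-((tert-butyldimethylsilyl)oxy)propanoyl]-3-ethynyl-2,4-dimethylhexanal
Product: 12 (4R)-1-((tert-butyldimethylsilyl)oxy)-4,6-dimethyl-4-[(3S,4R)-4-methylhex-1-yn-3-yl]-7-(trimethylsilyl)hept-5-en-3-one (5E/5Z mixture)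
Conditions: EtPPh3Br, n-BuLi, THF, 0 °C; ICH2SiMe3; n-BuLi, −78 °C; then 11, −78 °C → rt
Reagents that add atoms: ethyltriphenylphosphonium bromide, CC[P+](c1ccccc1)(c1ccccc1)c1ccccc1.[Br-]; (iodomethyl)trimethylsilane, C[Si](C)(C)CI
Why: Wittig olefination with the β-silyl ylide generated in one pot (ethylidene ylide alkylated by ICH2SiMe3 and deprotonated again) converts the aldehyde, far more reactive than the hindered ketone, into the trisubstituted allylsilane; the alkene geometry is immaterial because both isomers react through the same carbon in step 13.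

Step 9
Reactants: 12 allylsilane alkyne (see list); 13 (E)-3-iodoprop-2-en-1-ol
Product: 14 (2E,6S,7R)-6-[(2R)-butan-2-yl]-10-((tert-butyldimethylsilyl)oxy)-1-hydroxy-7-methyl-7-[2-methyl-3-(trimethylsilyl)prop-1-en-1-yl]dec-2-en-4-yn-8-one
Conditions: Pd(PPh3)4 (5 mol %), CuI (10 mol %), i-Pr2NH, THF, rt
Reagents that add atoms: none
Why: Sonogashira coupling of the terminal alkyne with the vinyl iodide proceeds with retention of the E geometry and tolerates the free alcohol, ketone and allylsilane.

Step 10
Reactants: 14 enynol (see list)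
Product: 15 (2E,4Z,6S,7S)-6-[(2R)-butan-2-yl]-10-((tert-butyldimethylsilyl)oxy)-1-hydroxy-7-methyl-7-[2-methyl-3-(trimethylsilyl)prop-1-en-1-yl]deca-2,4-dien-8-one
Conditions: Zn(Cu/Ag) (zinc dust activated with Cu(OAc)2 and AgNO3), MeOH–H2O, 40 °C
Reagents that add atoms: none
Why: Semi-reduction of the conjugated enyne by activated zinc delivers both hydrogens cis and gives the 4Z alkene, leaving the E alkene, the allylsilane and the ketone untouched.

Step 11
Reactants: 15 (2E,4Z)-dienol (see list)
Product: 16 [(2R,3R)-3-[(1Z,3S,4S)-3-[(2R)-butan-2-yl]-7-((tert-butyldimethylsilyl)oxy)-4-methyl-4-[2-methyl-3-(trimethylsilyl)prop-1-en-1-yl]-5-oxohept-1-en-1-yl]oxiran-2-yl]methanol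
Conditions: Ti(OiPr)4 (cat.), D-(−)-diethyl tartrate, t-BuOOH, 4 Å MS, CH2Cl2, −25 °C
Reagents that add atoms: tert-butyl hydroperoxide, CC(C)(C)OO
Why: Sharpless asymmetric epoxidation: only the allylic alcohol double bond is epoxidised, and the D-(−)-tartrate complex delivers oxygen to the face that gives the (2R,3R)-epoxide (reagent control, the remote centres having no say).

Step 12
Reactants: 16 epoxy alcohol (see list)
Product: 17 (2S,3R)-3-[(1Z,3S,4S)-3-[(2R)-butan-2-yl]-7-((tert-butyldimethylsilyl)oxy)-4-methyl-4-[2-methyl-3-(trimethylsilyl)prop-1-en-1-yl]-5-oxohept-1-en-1-yl]oxirane-2-carbaldehyde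
Conditions: Dess–Martin periodinane, pyridine, CH2Cl2, 0 °C; used at once
Reagents that add atoms: none
Why: Dess–Martin oxidation buffered with pyridine gives the epoxy aldehyde without opening the vinyl epoxide or protodesilylating the allylsilane, and the centre next to the new carbonyl is configurationally safe because it is part of the epoxide.

Step 13
Reactants: 17 epoxy aldehyde (see list)
Product: 19 3-((tert-butyldimethylsilyl)oxy)-1-[(1S,2S,4aR,5S,6R,8aR)-2-[(2R)-butan-2-yl]-5,6-dihydroxy-1-methyl-8-methylidene-1,2,4a,5,6,7,8,8a-octahydronaphthalen-1-yl]propan-1-one, via dimethylaluminium alkoxide of the isopropenylcyclohexenyl hydroxy aldehyde 18 (not isolated)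
Conditions: Me2AlCl (3 equiv), CH2Cl2, −78 → −20 °C; aq. Rochelle salt
Reagents that add atoms: none
Why: Me2AlCl chelates the epoxy aldehyde, and the allylsilane π bond opens the epoxide at its allylic carbon C4a with inversion (forming C4a–C8a); the β-silyl cation loses Me3Si to chloride and leaves the isopropenyl cyclohexene 18, so ring A closes by an exo opening of the epoxide C–O bond in a silyl-terminated cation–olefin cyclisation of the neryl-to-limonene type. The aluminium alkoxide at C5 and excess Lewis acid then activate the neighbouring aldehyde for a type 2 intramolecular carbonyl-ene reaction: the isopropenyl CH2 bonds to C6 (forming C6–C7), a methyl hydrogen passes to oxygen, and ring B closes as a six-membered ring with the ene double bond inside the forming ring, leaving the methylene at C8. The closest known reactions are Lewis acid-promoted additions of allylsilanes to epoxides and alkylaluminium halide-promoted type 2 carbonyl-ene cyclisations, including tandem ene sequences that build 3-methylenecyclohexanols from enals. C4a follows from anti opening of the (2S,3R)-epoxide and C5 is carried over from the epoxidation; C8a is set by the half-chair in which the C4a side chain is pseudo-equatorial, since the alternative puts it syn-diaxial to the acyl group on C1, and this gives the trans ring fusion; the C6 hydroxyl should become axial (cis to the C5 oxygen) because the concerted hydrogen transfer from the methyl group requires an axial carbonyl oxygen in the chair. The step needs attack at the allylic epoxide carbon before the aldehyde is consumed, which the six-membered closure through the (Z) alkene and the allylic activation of that carbon secure, and it needs a regiodefined isopropenyl group, which the silicon secures.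

Step 14
Reactants: 19 methylidene decalin diol (see list)
Product: 20 3-((tert-butyldimethylsilyl)oxy)-1-[(1S,2S,4aR,5S,6R,8R,8aS)-2-[(2R)-butan-2-yl]-5,6-dihydroxy-1,8-dimethyl-1,2,4a,5,6,7,8,8a-octahydronaphthalen-1-yl]propan-1-one
Conditions: Mn(dpm)3 (10 mol %), PhSiH3, t-BuOOH, i-PrOH, rt
Reagents that add atoms: none
Why: Metal hydride hydrogen atom transfer (MHAT) hydrogenation: Mn–H adds a hydrogen atom only to the 1,1-disubstituted alkene (tertiary radical), not to the 1,2-disubstituted ring alkene, and the second hydrogen is delivered axially so that the C8 methyl ends equatorial, the thermodynamically preferred (8R) epimer.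

Step 15
Reactants: 21 3-methylpent-2-enedioic acid (3-methylglutaconic acid, E/Z mixture)
Product: 22 4-methyl-2H-pyran-2,6(3H)-dione (3-methylglutaconic anhydride)
Conditions: Ac2O, reflux; evaporation
Reagents that add atoms: none
Why: Cyclodehydration with acetic anhydride; only the Z diacid can close the six-membered anhydride, and the E isomer equilibrates through the enolisable CH2 under the conditions, so the ring fixes the Z geometry needed in the target.

Step 16
Reactants: 20 decalin diol (see list); 22 3-methylglutaconic anhydride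
Product: 24 tandyukisin C O-TBS ether (C5 (Z)-4-carboxy-3-methylbut-3-enoate of 20), via 5,6-O-dibutylstannylene acetal 23 (not isolated)
Conditions: Bu2SnO, toluene, reflux (−H2O); then 22, CH2Cl2, 0 °C → rt; aq. citric acid
Reagents that add atoms: none
Why: Stannylene acetal-directed acylation: in the dibutylstannylene acetal of the cis-diol the equatorial C5 oxygen is the nucleophilic one, and it should open the anhydride at the non-conjugated, more electrophilic carbonyl (as itaconic anhydride does), giving the half ester with the Z double bond conjugated to the free acid.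

Step 17
Reactants: 24 tandyukisin C O-TBS ether
Product: 25 tandyukisin C
Conditions: HF·pyridine, THF–pyridine, 0 °C
Reagents that add atoms: none
Why: Fluoride-mediated cleavage of the primary silyl ether with buffered HF·pyridine leaves the ester, the acid, the secondary alcohol and the β-hydroxy ketone intact.

Compound list

1 | 3-((tert-butyldimethylsilyl)oxy)propanal | O=CCCO[Si](C)(C)C(C)(C)C | starting material
2 | methyl propanoate | CCC(=O)OC | starting material
3 | methyl 5-((tert-butyldimethylsilyl)oxy)-3-hydroxy-2-methylpentanoate (mixture of diastereomers) | COC(=O)C(C)C(O)CCO[Si](C)(C)C(C)(C)C | intermediate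
4 | methyl 5-((tert-butyldimethylsilyl)oxy)-2-methyl-3-oxopentanoate (racemic) | COC(=O)C(C)C(=O)CCO[Si](C)(C)C(C)(C)C | intermediate
5 | (R)-2-methylbutan-1-ol | OC[C@H](C)CC | starting material
6 | (R)-2-methylbutanal | O=C[C@H](C)CC | intermediate
7 | (4R)-4-methylhex-1-yn-3-ol (both C3 epimers) | C#CC(O)[C@H](C)CC | intermediate
8 | (4R)-4-methylhex-1-yn-3-yl 2,3,4,5,6-pentafluorobenzoate (both C3 epimers) | C#CC(OC(=O)c1c(F)c(F)c(F)c(F)c1F)[C@H](C)CC | intermediate
9 | methyl (2R,3S,4R)-2-[3-((tert-butyldimethylsilyl)oxy)propanoyl]-3-ethynyl-2,4-dimethylhexanoate | C#C[C@H]([C@H](C)CC)[C@](C)(C(=O)CCO[Si](C)(C)C(C)(C)C)C(=O)OC | intermediate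
10 | (2S,3S,4R)-2-[3-((tert-butyldimethylsilyl)oxy)-1-hydroxypropyl]-3-ethynyl-2,4-dimethylhexan-1-ol (both carbinol epimers) | C#C[C@H]([C@H](C)CC)[C@](C)(C(O)CCO[Si](C)(C)C(C)(C)C)CO | intermediate
11 | (2S,3S,4R)-2-[3-((tert-butyldimethylsilyl)oxy)propanoyl]-3-ethynyl-2,4-dimethylhexanal | C#C[C@H]([C@H](C)CC)[C@](C)(C(=O)CCO[Si](C)(C)C(C)(C)C)C=O | intermediate
12 | (4R)-1-((tert-butyldimethylsilyl)oxy)-4,6-dimethyl-4-[(3S,4R)-4-methylhex-1-yn-3-yl]-7-(trimethylsilyl)hept-5-en-3-one (5E/5Z mixture) | C#C[C@H]([C@H](C)CC)[C@](C)(C(=O)CCO[Si](C)(C)C(C)(C)C)C=C(C)C[Si](C)(C)C | intermediate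
13 | (E)-3-iodoprop-2-en-1-ol | OC/C=C/I | starting material
14 | (2E,6S,7R)-6-[(2R)-butan-2-yl]-10-((tert-butyldimethylsilyl)oxy)-1-hydroxy-7-methyl-7-[2-methyl-3-(trimethylsilyl)prop-1-en-1-yl]dec-2-en-4-yn-8-one (allylsilane E/Z mixture) | OC/C=C/C#C[C@H]([C@H](C)CC)[C@](C)(C(=O)CCO[Si](C)(C)C(C)(C)C)C=C(C)C[Si](C)(C)C | intermediate
15 | (2E,4Z,6S,7S)-6-[(2R)-butan-2-yl]-10-((tert-butyldimethylsilyl)oxy)-1-hydroxy-7-methyl-7-[2-methyl-3-(trimethylsilyl)prop-1-en-1-yl]deca-2,4-dien-8-one (allylsilane E/Z mixture) | OC/C=C/C=C\[C@H]([C@H](C)CC)[C@](C)(C(=O)CCO[Si](C)(C)C(C)(C)C)C=C(C)C[Si](C)(C)C | intermediate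
16 | [(2R,3R)-3-[(1Z,3S,4S)-3-[(2R)-butan-2-yl]-7-((tert-butyldimethylsilyl)oxy)-4-methyl-4-[2-methyl-3-(trimethylsilyl)prop-1-en-1-yl]-5-oxohept-1-en-1-yl]oxiran-2-yl]methanol | OC[C@H]1O[C@@H]1/C=C\[C@H]([C@H](C)CC)[C@](C)(C(=O)CCO[Si](C)(C)C(C)(C)C)C=C(C)C[Si](C)(C)C | intermediate
17 | (2S,3R)-3-[(1Z,3S,4S)-3-[(2R)-butan-2-yl]-7-((tert-butyldimethylsilyl)oxy)-4-methyl-4-[2-methyl-3-(trimethylsilyl)prop-1-en-1-yl]-5-oxohept-1-en-1-yl]oxirane-2-carbaldehyde | O=C[C@H]1O[C@@H]1/C=C\[C@H]([C@H](C)CC)[C@](C)(C(=O)CCO[Si](C)(C)C(C)(C)C)C=C(C)C[Si](C)(C)C | intermediate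
18 | dimethylaluminium alkoxide of (2S)-2-hydroxy-2-[4-[(2R)-butan-2-yl]-5-methyl-5-[3-((tert-butyldimethylsilyl)oxy)propanoyl]-6-(prop-1-en-2-yl)cyclohex-2-en-1-yl]acetaldehyde (C1 and C6 substituents trans, ring centres as in 19) | CC[C@@H](C)[C@H]1C=C[C@@H]([C@H](O[Al](C)C)C=O)[C@H](C(C)=C)[C@@]1(C)C(=O)CCO[Si](C)(C)C(C)(C)C | intermediate
19 | 3-((tert-butyldimethylsilyl)oxy)-1-[(1S,2S,4aR,5S,6R,8aR)-2-[(2R)-butan-2-yl]-5,6-dihydroxy-1-methyl-8-methylidene-1,2,4a,5,6,7,8,8a-octahydronaphthalen-1-yl]propan-1-one (trans-fused, 5-OH equatorial, 6-OH axial) | CC[C@@H](C)[C@H]1C=C[C@H]2[C@H](O)[C@H](O)CC(=C)[C@@H]2[C@@]1(C)C(=O)CCO[Si](C)(C)C(C)(C)C | intermediate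
20 | 3-((tert-butyldimethylsilyl)oxy)-1-[(1S,2S,4aR,5S,6R,8R,8aS)-2-[(2R)-butan-2-yl]-5,6-dihydroxy-1,8-dimethyl-1,2,4a,5,6,7,8,8a-octahydronaphthalen-1-yl]propan-1-one | CC[C@@H](C)[C@H]1C=C[C@H]2[C@H](O)[C@H](O)C[C@@H](C)[C@@H]2[C@@]1(C)C(=O)CCO[Si](C)(C)C(C)(C)C | intermediate
21 | 3-methylpent-2-enedioic acid (3-methylglutaconic acid, E/Z mixture) | CC(=CC(=O)O)CC(=O)O | starting material
22 | 4-methyl-2H-pyran-2,6(3H)-dione (3-methylglutaconic anhydride) | CC1=CC(=O)OC(=O)C1 | intermediate
23 | 5,6-O-dibutylstannylene acetal of 20 | CC[C@@H](C)[C@H]1C=C[C@H]2[C@@H]3O[Sn](CCCC)(CCCC)O[C@@H]3C[C@@H](C)[C@@H]2[C@@]1(C)C(=O)CCO[Si](C)(C)C(C)(C)C | intermediate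
24 | tandyukisin C O-TBS ether: (2Z)-3-methylpent-2-enedioic acid esterified through its C5 carboxyl with the C5 hydroxyl of 20 | CC[C@@H](C)[C@H]1C=C[C@H]2[C@H](OC(=O)C/C(C)=C\C(=O)O)[C@H](O)C[C@@H](C)[C@@H]2[C@@]1(C)C(=O)CCO[Si](C)(C)C(C)(C)C | intermediate
25 | tandyukisin C (decalin numbering above: 1S,2S,4aR,5S,6R,8R,8aS; sec-butyl R; side-chain alkene Z) | CC[C@@H](C)[C@H]1C=C[C@H]2[C@H](OC(=O)C/C(C)=C\C(=O)O)[C@H](O)C[C@@H](C)[C@@H]2[C@@]1(C)C(=O)CCO | target

Total step count: 17 (steps 1–2 and step 15 are side branches).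
Longest linear sequence: 14 steps (5 → 7 → 8 → 9 → 10 → 11 → 12 → 14 → 15 → 16 → 17 → 19 → 20 → 24 → 25).

Steps most likely to fail

Step 13. The ionised vinyl epoxide may be intercepted before the hindered allylsilane reaches C4a (hydride or formyl shift, opening by chloride), a free allyl cation may erode the inversion at C4a, or the ene closure may place the C6–O bond equatorial. The fallback runs the two closures apart and sets out from 16. Me2AlCl (2.2 equiv, CH2Cl2, −78 °C) turns the epoxy alcohol, as its chelating aluminium alkoxide, into the cyclohexene diol F1 by the same allylsilane opening at the allylic epoxide carbon. TEMPO/PhI(OAc)2 then oxidises only the primary hydroxyl to the hydroxy aldehyde F2. A separate type 2 carbonyl-ene reaction (Me2AlCl, CH2Cl2, −78 °C) closes ring B and returns the route at 19.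

Step 5. The copper allenylidene may eliminate to an enyne, the tetrasubstituted enol may attack the branched γ-carbon too slowly, and facial control at the acyclic quaternary carbon may be poor. The fallback sets the same two centres by an organocatalytic Michael addition and sets out from 4 and 6 (made from 5 as in step 3). Aldehyde 6 is condensed with nitromethane (Henry reaction, then MsCl/Et3N) to (R,E)-3-methyl-1-nitropent-1-ene F3. Ketoester 4 is added to F3 under a cinchona-derived bifunctional squaramide catalyst to give the nitro keto ester F4. LiBH4 reduces ketone and ester to the nitro diol F5, and Ac2O/pyridine gives the nitro diacetate F6. A Nef reaction (t-BuOK, then dimethyldioxirane) gives the aldehyde diacetate F7. The Ohira–Bestmann reagent with K2CO3 in MeOH then forms the alkyne and cleaves both acetates in the same pot, which returns the route at 10.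

Step 16. The tin alkoxide may open the anhydride at the conjugated carbonyl, the glutaconate may isomerise from Z to E or lose conjugation, and the axial C6 hydroxyl may be acylated. The fallback brings the acid in with its regiochemistry fixed and sets out from 22 and 20. Anhydride 22 is opened with allyl alcohol to the mono-allyl ester F8 and esterified again (allyl bromide, K2CO3) to diallyl (Z)-3-methylpent-2-enedioate F9, the same diester from either mode of opening. One equivalent of LiOH at 0 °C cleaves the more reactive non-conjugated ester to the half acid F10. F10 is coupled to the equatorial C5 hydroxyl of 20 (DCC, catalytic DMAP, 0 °C) to give the allyl ester F11. Pd(PPh3)4 with morpholine removes the allyl group and returns the route at 24.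

Further compounds

F1 | step 13 | 1-[2-[(2R)-butan-2-yl]-5-[(1S)-1,2-dihydroxyethyl]-1-methyl-6-(prop-1-en-2-yl)cyclohex-3-en-1-yl]-3-((tert-butyldimethylsilyl)oxy)propan-1-one (ring centres as in 18) | CC[C@@H](C)[C@H]1C=C[C@@H]([C@H](O)CO)[C@H](C(C)=C)[C@@]1(C)C(=O)CCO[Si](C)(C)C(C)(C)C
F2 | step 13 | (2S)-2-hydroxy-2-[4-[(2R)-butan-2-yl]-5-methyl-5-[3-((tert-butyldimethylsilyl)oxy)propanoyl]-6-(prop-1-en-2-yl)cyclohex-2-en-1-yl]acetaldehyde (ring centres as in 18) | CC[C@@H](C)[C@H]1C=C[C@@H]([C@H](O)C=O)[C@H](C(C)=C)[C@@]1(C)C(=O)CCO[Si](C)(C)C(C)(C)C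
F3 | step 5 | (R,E)-3-methyl-1-nitropent-1-ene | [O-][N+](=O)/C=C/[C@H](C)CC
F4 | step 5 | methyl (2R,3R,4R)-2-[3-((tert-butyldimethylsilyl)oxy)propanoyl]-2,4-dimethyl-3-(nitromethyl)hexanoate | [O-][N+](=O)C[C@H]([C@H](C)CC)[C@](C)(C(=O)CCO[Si](C)(C)C(C)(C)C)C(=O)OC
F5 | step 5 | nitro diol from reduction of F4 (both carbinol epimers) | [O-][N+](=O)C[C@H]([C@H](C)CC)[C@](C)(C(O)CCO[Si](C)(C)C(C)(C)C)CO
F6 | step 5 | diacetate of nitro diol F5 | [O-][N+](=O)C[C@H]([C@H](C)CC)[C@](C)(C(OC(C)=O)CCO[Si](C)(C)C(C)(C)C)COC(C)=O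
F7 | step 5 | aldehyde diacetate from the Nef reaction of F6 | O=C[C@H]([C@H](C)CC)[C@](C)(C(OC(C)=O)CCO[Si](C)(C)C(C)(C)C)COC(C)=O
F8 | step 16 | (Z)-3-methyl-5-oxo-5-(prop-2-en-1-yloxy)pent-2-enoic acid | C=CCOC(=O)C/C(C)=C\C(=O)O
F9 | step 16 | diallyl (Z)-3-methylpent-2-enedioate | C=CCOC(=O)C/C(C)=C\C(=O)OCC=C
F10 | step 16 | (Z)-3-methyl-5-oxo-5-(prop-2-en-1-yloxy)pent-3-enoic acid | OC(=O)C/C(C)=C\C(=O)OCC=C
F11 | step 16 | allyl ester of 24 | CC[C@@H](C)[C@H]1C=C[C@H]2[C@H](OC(=O)C/C(C)=C\C(=O)OCC=C)[C@H](O)C[C@@H](C)[C@@H]2[C@@]1(C)C(=O)CCO[Si](C)(C)C(C)(C)C
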